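(Readings and results come from a simulation with constants of no real substance; noise was put on by code.)

At late times the runs read best: at 12.0 h the ochre run has 85.0% of the substrate pool (left-handed substrate and right-handed substrate together) left, and at 12.0 h the green run has 83.0%, with a scatter of 1.5 percentage points per reading. The quick number wanted for the flask, and the hunch of a steady rate, go best through this fraction left. Its logarithm, sign turned and divided by the time, gives 0.0135 /h for ochre and 0.0155 /h for green. Their mean, 0.0145 /h, is the pool constant, an apparent first-order rate constant for the fall of the fraction left.

common to all: left-handed substrate 20 mM; right-handed substrate 20 mM; added ligand 17 µM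
- ochre: solid reagent 44 mM; catalyst 28 µM; run made earlier
- green: solid reagent 44 mM; catalyst 44 µM; run made earlier
- flask: solid reagent 44.0 mM; catalyst 20 µM; time 20 h

- ochre (time / h: left-handed product / %, right-handed product / %, left-handed substrate / %): 1.00: 1, 1, 49; 2.00: 3, 0, 48; 5.00: 5, 2, 46; 12.0: 15, 0, 39
- green (time / h: left-handed product / %, right-handed product / %, left-handed substrate / %): 1.00: 0, 0, 47; 2.00: 1, 0, 48; 5.00: 8, 0, 44; 12.0: 16, 1, 41

(scatter of a reading: 1.5 percentage points)

Green holds 1.57 times the c(catalyst) of ochre, yet its constant is 1.15 times that of ochre, and the products differ by 2 points, near the scatter. The flask sits lower in c(catalyst) than either run, but higher than c(added ligand), at 20 µM against 17 µM. Carrying the constant over is therefore a bet. On that bet the flask keeps 74.8% of its pool at 20 h, so 25.2% has reacted.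

- excess of left-handed product over right-handed product in the product at 2.0 h
- excess of left-handed product over right-handed product in the product at 20 h
- part of the left-handed substrate and right-handed substrate charged together that has reacted at 20 h

- catalyst is single-handed; left-handed substrate and right-handed substrate are mirror images of each other, charged as a racemate, each of them at the stated concentration
- solid reagent is a solid; its amount is given per volume of the solution
- the analysis behind the earlier runs scatters by 1.5 percentage points, standard deviation
- at the start none of the solid reagent is in solution
- an excess is below zero if the other one leads

For the excess at 2.0 h the forecast gives 96% (80% to 100%), for the excess at 20 h it gives 96% (88% to 100%), and for the part reacted at 20 h it gives 25% (13% to 31%), reasoning that the flask is “still above the ligand level, so I expect the same rate”.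

In the same order the flask gives 95.1%, 94.9% and 24.6%, each inside its forecast range.

    partner + catalyst + left-handed substrate → catalyst + left-handed product (k = 2000 /M²/s)
    partner + catalyst + right-handed substrate → catalyst + right-handed product (k = 49.0 /M²/s)
    left-handed substrate ⇌ right-handed substrate (k = 4.30 × 10⁻⁵ /s)
    catalyst + added ligand ⇌ idle complex, settled at all times (K = 53000 /M)
    partner → decomposed reagent (k = 4.80 × 10⁻⁵ /s)
    solid reagent ⇌ partner, rate k6*(cs6 - [partner]) while solid is left; crystals form when [partner] > cs6 (solubility = 4.90 mM, k = 3.40 × 10⁻⁵ /s)

The pool constant of the flask comes to 0.0141 /h, against 0.0145 /h carried. The carried constant does not hold in the neighbouring flask, which has 0.0080 mM of catalyst, less than c(added ligand). Its excesses stand at 95.2% and 94.9%, but 18.9% has reacted at 20 h, so its pool constant is 0.0105 /h. That is 0.745 times the constant of the flask, for 0.400 times its catalyst. In that neighbour, partner stands at 0.715 mM at 20.0 h, against 0.355 mM in the flask, and decomposed reagent at 2.18 mM, against 1.05 mM.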